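**Retrosynthetic overview**

1. Target 19 comes from the protected isocoumarin 18 by one acid-mediated removal of two methoxymethyl ethers and one silyl ether.
2. 18 comes from benzoic acid 16 and dienoyl sulfoxonium ylide 13 by a carboxylate-directed C-H annulation under trivalent rhodium. It forms C4a-C4 and O2-C3 and closes the pyranone ring (C1, O2, C3, C4, C4a, C8a) last, with the side chain already on C3. The plan rests on one structural fact: in the 5-chloro-2,4-dioxygenated benzoic acid, C8 carries oxygen, so C4a is the only carbon next to the carboxyl-bearing C8a that still has a hydrogen, and the C5 chlorine is in place beforehand.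
3. 13 comes from dienoic acid 10 (as its chloride) and dimethylsulfoxonium methylide; 10 comes from oxolane aldehyde 7 and phosphonate 8 by a vinylogous Horner-Wadsworth-Emmons reaction.
4. 7 comes from 2-deoxy-L-ribose 1. Sugar C4 and C3 become oxolane C2 and C3; oxolane C5 is set by reduction of a methyl hemiketal. The oxolane ring is therefore the first ring made and the benzene ring is bought.
5. 16 comes from 5-chloro-2,4-dihydroxybenzoic acid 14 by exhaustive methoxymethylation and ester hydrolysis.

Key step: step 12

Remark: 2-deoxy-L-ribose 1 is written as the open-chain aldehyde but reacts as its cyclic hemiacetal. Oxolane atoms are numbered O1, C2 (side chain), C3 (oxygen), C4, C5 (methyl); isocoumarin atoms are numbered C1 to C8a.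

**Route**

Step 1
Reactants: 1 2-deoxy-L-ribose
Product: 2 2-deoxy-L-ribono-1,4-lactone, (4R,5S)-4-hydroxy-5-(hydroxymethyl)oxolan-2-one
Conditions: Br2, H2O, rt; concentrate
Reagents that add atoms: none
Why: Bromine-water oxidation of the aldose hemiacetal gives the aldonic acid, which closes to the five-membered 1,4-lactone on concentration, and the two carbinol centres are not involved.

Step 2
Reactants: 2 2-deoxy-L-ribono-1,4-lactone
Product: 3 (4R,5S)-4-(tert-butyldimethylsilyloxy)-5-[(tert-butyldimethylsilyloxy)methyl]oxolan-2-one
Conditions: TBSCl, imidazole, DMF, rt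
Reagents that add atoms: tert-butyldimethylsilyl chloride, CC(C)(C)[Si](C)(C)Cl
Why: Imidazole-promoted silylation protects both hydroxyl groups, so the lactone carbonyl is the only electrophile left for step 3.

Step 3
Reactants: 3 bis-silylated lactone
Product: 4 (4R,5S)-4-(tert-butyldimethylsilyloxy)-5-[(tert-butyldimethylsilyloxy)methyl]-2-methyloxolan-2-ol (mixture of anomers, used crude)
Conditions: MeLi, THF, −78 °C; H2O quench
Reagents that add atoms: methyllithium, [Li]C
Why: Organolithium addition to a lactone stops at the tetrahedral lithium alkoxide at −78 °C, so one methyl group is delivered and the methyl ketose is obtained as its cyclic hemiketal.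

Step 4
Reactants: 4 methyl hemiketal
Product: 5 (2S,3R,5R)-3-(tert-butyldimethylsilyloxy)-2-[(tert-butyldimethylsilyloxy)methyl]-5-methyloxolane
Conditions: Et3SiH, BF3·OEt2, CH2Cl2, −78 °C
Reagents that add atoms: none
Why: In this ionic hydrogenation BF3 generates the methyl-substituted five-membered oxocarbenium ion and Et3SiH attacks its envelope from the inside face, syn to the pseudoaxial C3 silyloxy group, so the new C5-H is cis to C3-O and the methyl group ends cis to the C2 side arm (5R), the sense known from reductions of 2-deoxyribose-derived hemiketals to β-C-glycosides.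

Step 5
Reactants: 5 bis-silyl ether
Product: 6 [(2S,3R,5R)-3-(tert-butyldimethylsilyloxy)-5-methyloxolan-2-yl]methanol
Conditions: TFA/H2O/THF (1:1:4), 0 °C
Reagents that add atoms: none
Why: The primary silyl ether is hydrolysed far faster than the hindered secondary one in cold aqueous TFA, a selective deprotection that is routine for bis-silylated 2-deoxyribose derivatives.

Step 6
Reactants: 6 primary alcohol
Product: 7 (2R,3R,5R)-3-(tert-butyldimethylsilyloxy)-5-methyloxolane-2-carbaldehyde (descriptor at C2 changes by priority only)
Conditions: Dess–Martin periodinane, CH2Cl2, 0 °C → rt; used at once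
Reagents that add atoms: none
Why: Dess–Martin oxidation is non-basic, so the α-alkoxy aldehyde should form without epimerisation at C2 or β-elimination of the C3 silyloxy group.

Step 7
Reactants: 7 oxolane aldehyde; 8 triethyl 4-phosphonocrotonate
Product: 9 ethyl (2E,4E)-5-[(2S,3R,5R)-3-(tert-butyldimethylsilyloxy)-5-methyloxolan-2-yl]penta-2,4-dienoate
Conditions: LiN(SiMe3)2, THF, −78 → 0 °C
Reagents that add atoms: none
Why: In this vinylogous Horner–Wadsworth–Emmons olefination the lithium anion of 8 attacks the aldehyde through the carbon next to phosphorus and syn-elimination of phosphate gives the new E double bond, while the existing E double bond is kept.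

Step 8
Reactants: 9 ethyl dienoate
Product: 10 (2E,4E)-5-[(2S,3R,5R)-3-(tert-butyldimethylsilyloxy)-5-methyloxolan-2-yl]penta-2,4-dienoic acid
Conditions: LiOH, THF/MeOH/H2O, rt; 1 M HCl to pH 4, 0 °C
Reagents that add atoms: lithium hydroxide, [Li+].[OH-]
Why: Hydroxide saponification of the ethyl ester is tolerated by the secondary silyl ether and the diene at room temperature, and the acid is liberated at pH 4.

Step 9
Reactants: 10 dienoic acid; 11 trimethylsulfoxonium iodide
Product: 13 (3E,5E)-1-[dimethyl(oxo)-λ6-sulfanylidene]-6-[(2S,3R,5R)-3-(tert-butyldimethylsilyloxy)-5-methyloxolan-2-yl]hexa-3,5-dien-2-one, via dienoyl chloride 12 (not isolated)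
Conditions: 1-chloro-N,N,2-trimethylprop-1-en-1-amine, CH2Cl2, 0 °C; then added to Me2S(O)=CH2 (from 11, KOtBu, THF, reflux), −20 → 0 °C
Reagents that add atoms: none
Why: The acid is turned into its chloride under neutral conditions and dimethylsulfoxonium methylide is acylated at carbon, a second equivalent removing the proton of the acylsulfoxonium salt (the standard synthesis of acyl sulfoxonium ylides), and the chloride is chosen because acyl substitution is then much faster than the conjugate addition that the methylide would undergo with the dienoate ester.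

Step 10
Reactants: 14 5-chloro-2,4-dihydroxybenzoic acid
Product: 15 methoxymethyl 5-chloro-2,4-bis(methoxymethoxy)benzoate
Conditions: MOMCl, iPr2NEt, DMF, 0 → 40 °C
Reagents that add atoms: chloromethyl methyl ether, COCCl
Why: Exhaustive O-alkylation with chloromethyl methyl ether under amine base protects both phenols as acetals and converts the acid into its methoxymethyl ester.

Step 11
Reactants: 15 methoxymethyl ester
Product: 16 5-chloro-2,4-bis(methoxymethoxy)benzoic acid
Conditions: NaOH (aq), MeOH/THF, 50 °C; 1 M HCl to pH 4, 0 °C
Reagents that add atoms: sodium hydroxide, [Na+].[OH-]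
Why: Hydroxide cleaves the acyl-oxygen bond of the methoxymethyl ester while the aryl methoxymethyl ethers are inert to base, and cold acidification to pH 4 frees the acid without touching the acetals.

Step 12
Reactants: 16 5-chloro-2,4-bis(methoxymethoxy)benzoic acid; 13 dienoyl sulfoxonium ylide
Product: 18 3-[(1E,3E)-4-[(2S,3R,5R)-3-(tert-butyldimethylsilyloxy)-5-methyloxolan-2-yl]buta-1,3-dien-1-yl]-5-chloro-6,8-bis(methoxymethoxy)-1H-isochromen-1-one, via keto acid 17 (not isolated)
Conditions: [Rh(C5Me5)Cl2]2 (5 mol%), NaOAc, CF3CH2OH/ClCH2CH2Cl, 70 °C, Ar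
Reagents that add atoms: none
Why: The acetate-ligated trivalent rhodium binds the carboxylate of 16 and cleaves the neighbouring C4a-H bond by acetate-assisted metalation-deprotonation to a five-membered aryl-rhodium chelate; ylide 13 then coordinates through its carbanionic carbon, loses dimethyl sulfoxide to give a rhodium carbene, the aryl group migrates to that carbon (C4a-C4), and protonolysis releases keto acid 17 and the catalyst. The carboxyl oxygen of 17 adds to the C3 ketone in a 6-exo-trig closure and loss of water gives the enol lactone (O2-C3), which completes the pyranone ring in the same flask. The closest known reaction type is the carboxylate-directed annulation of benzoic acids with acyl sulfoxonium ylides to 3-substituted isocoumarins under [Rh(C5Me5)Cl2]2 and related catalysts, applied here to a conjugated dienoyl ylide. No stereocentre is formed, and the three oxolane centres and the (E,E)-diene lie away from the reacting atoms in an acetate-buffered medium that also spares the acetals and the silyl ether. Site selectivity needs no control because C8 carries oxygen and C4a-H is the only C-H beside the carboxyl-bearing carbon. Chemoselectivity for insertion over cyclopropanation of the diene or O-alkylation of the acid relies on the carbene forming only on the aryl-rhodium centre, where aryl migration is intramolecular and fast, and on keeping the acid as its sodium salt.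

Step 13
Reactants: 18 protected isocoumarin
Product: 19 5-chloro-6,8-dihydroxy-3-[(1E,3E)-4-[(2S,3R,5R)-3-hydroxy-5-methyloxolan-2-yl]buta-1,3-dien-1-yl]-1H-isochromen-1-one (CNP0086741.5)
Conditions: HCl (1.25 M in MeOH), 0 °C → rt
Reagents that add atoms: none
Why: Acid-catalysed acetal exchange with methanol removes both methoxymethyl groups and methanolysis removes the silyl ether in the same flask, while the lactone, the aryl chloride and the dienyl ether of the oxolane (whose ionisation would give a cation next to a β-hydroxyl group and an electron-poor isocoumarin) should survive dilute HCl at or below room temperature.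

**Compound list**

1 | 2-deoxy-L-ribose | O=CC[C@@H](O)[C@@H](O)CO | starting material
2 | (4R,5S)-4-hydroxy-5-(hydroxymethyl)oxolan-2-one | O=C1C[C@@H](O)[C@H](CO)O1 | intermediate
3 | (4R,5S)-4-(tert-butyldimethylsilyloxy)-5-[(tert-butyldimethylsilyloxy)methyl]oxolan-2-one | O=C1C[C@@H](O[Si](C)(C)C(C)(C)C)[C@H](CO[Si](C)(C)C(C)(C)C)O1 | intermediate
4 | (4R,5S)-4-(tert-butyldimethylsilyloxy)-5-[(tert-butyldimethylsilyloxy)methyl]-2-methyloxolan-2-ol, anomer mixture | CC1(O)C[C@@H](O[Si](C)(C)C(C)(C)C)[C@H](CO[Si](C)(C)C(C)(C)C)O1 | intermediate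
5 | (2S,3R,5R)-3-(tert-butyldimethylsilyloxy)-2-[(tert-butyldimethylsilyloxy)methyl]-5-methyloxolane | C[C@@H]1C[C@@H](O[Si](C)(C)C(C)(C)C)[C@H](CO[Si](C)(C)C(C)(C)C)O1 | intermediate
6 | [(2S,3R,5R)-3-(tert-butyldimethylsilyloxy)-5-methyloxolan-2-yl]methanol | C[C@@H]1C[C@@H](O[Si](C)(C)C(C)(C)C)[C@H](CO)O1 | intermediate
7 | (2R,3R,5R)-3-(tert-butyldimethylsilyloxy)-5-methyloxolane-2-carbaldehyde | C[C@@H]1C[C@@H](O[Si](C)(C)C(C)(C)C)[C@H](C=O)O1 | intermediate
8 | triethyl 4-phosphonocrotonate | CCOC(=O)/C=C/CP(=O)(OCC)OCC | starting material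
9 | ethyl (2E,4E)-5-[(2S,3R,5R)-3-(tert-butyldimethylsilyloxy)-5-methyloxolan-2-yl]penta-2,4-dienoate | C[C@@H]1C[C@@H](O[Si](C)(C)C(C)(C)C)[C@H](/C=C/C=C/C(=O)OCC)O1 | intermediate
10 | (2E,4E)-5-[(2S,3R,5R)-3-(tert-butyldimethylsilyloxy)-5-methyloxolan-2-yl]penta-2,4-dienoic acid | C[C@@H]1C[C@@H](O[Si](C)(C)C(C)(C)C)[C@H](/C=C/C=C/C(=O)O)O1 | intermediate
11 | trimethylsulfoxonium iodide | C[S+](C)(C)=O.[I-] | starting material
12 | (2E,4E)-5-[(2S,3R,5R)-3-(tert-butyldimethylsilyloxy)-5-methyloxolan-2-yl]penta-2,4-dienoyl chloride | C[C@@H]1C[C@@H](O[Si](C)(C)C(C)(C)C)[C@H](/C=C/C=C/C(=O)Cl)O1 | intermediate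
13 | (3E,5E)-1-[dimethyl(oxo)-λ6-sulfanylidene]-6-[(2S,3R,5R)-3-(tert-butyldimethylsilyloxy)-5-methyloxolan-2-yl]hexa-3,5-dien-2-one | C[C@@H]1C[C@@H](O[Si](C)(C)C(C)(C)C)[C@H](/C=C/C=C/C(=O)C=S(C)(C)=O)O1 | intermediate
14 | 5-chloro-2,4-dihydroxybenzoic acid | OC(=O)c1cc(Cl)c(O)cc1O | starting material
15 | methoxymethyl 5-chloro-2,4-bis(methoxymethoxy)benzoate | COCOC(=O)c1cc(Cl)c(OCOC)cc1OCOC | intermediate
16 | 5-chloro-2,4-bis(methoxymethoxy)benzoic acid | OC(=O)c1cc(Cl)c(OCOC)cc1OCOC | intermediate
17 | 3-chloro-4,6-bis(methoxymethoxy)-2-[(3E,5E)-6-[(2S,3R,5R)-3-(tert-butyldimethylsilyloxy)-5-methyloxolan-2-yl]-2-oxohexa-3,5-dien-1-yl]benzoic acid | C[C@@H]1C[C@@H](O[Si](C)(C)C(C)(C)C)[C@H](/C=C/C=C/C(=O)Cc2c(Cl)c(OCOC)cc(OCOC)c2C(=O)O)O1 | intermediate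
18 | 3-[(1E,3E)-4-[(2S,3R,5R)-3-(tert-butyldimethylsilyloxy)-5-methyloxolan-2-yl]buta-1,3-dien-1-yl]-5-chloro-6,8-bis(methoxymethoxy)-1H-isochromen-1-one | C[C@@H]1C[C@@H](O[Si](C)(C)C(C)(C)C)[C@H](/C=C/C=C/c2cc3c(Cl)c(OCOC)cc(OCOC)c3c(=O)o2)O1 | intermediate
19 | 5-chloro-6,8-dihydroxy-3-[(1E,3E)-4-[(2S,3R,5R)-3-hydroxy-5-methyloxolan-2-yl]buta-1,3-dien-1-yl]-1H-isochromen-1-one | C[C@@H]1C[C@@H](O)[C@H](/C=C/C=C/c2cc3c(Cl)c(O)cc(O)c3c(=O)o2)O1 | target

**Step count**

Total step count: 13. Longest linear sequence: 11 steps (steps 1 to 9, then 12 and 13).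

**Steps most likely to fail**

Step 12. Metalation of the C4a-H bond, which is flanked by chlorine and held only by a weakly bound carboxylate, may be slower than protonation of the ylide by the acid. The ylide would then be consumed by O-alkylation of the carboxylate, or the carbene would be diverted at the diene. The fallback sets out from acid 16, which is condensed with O-methylhydroxylamine (EDC·HCl, MeONH2·HCl, iPr2NEt, CH2Cl2) to give 5-chloro-N-methoxy-2,4-bis(methoxymethoxy)benzamide F1. F1 and ylide 13 are then joined with [Rh(C5Me5)Cl2]2 under the additive conditions that steer the known amide-directed annulation with sulfoxonium ylides to O-cyclisation. The anionic amide nitrogen binds rhodium more firmly and the carboxylic proton is gone; after C-H acylmethylation the amide carbonyl oxygen closes on the ketone and O-methylhydroxylamine is expelled. The sequence returns to the route at 18.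

Step 9. The basic methylide may deprotonate the dienoyl chloride at the vinylogous oxolane C2-H to give a vinylketene, which would erase the C2 configuration, or it may add in conjugate fashion. The fallback sets out from acid 10, which is esterified (EDC·HCl, 4-nitrophenol, DMAP, CH2Cl2) to 4-nitrophenyl (2E,4E)-5-[(2S,3R,5R)-3-(tert-butyldimethylsilyloxy)-5-methyloxolan-2-yl]penta-2,4-dienoate F2. This isolable active ester has no ketene pathway under the conditions used. Treatment with the preformed methylide in THF at 0 °C displaces 4-nitrophenoxide, the established active-ester route to acyl sulfoxonium ylides, and returns to the route at 13.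

Step 7. The strongly basic vinylogous phosphonate anion may give poor E selectivity at the new double bond, and may cause epimerisation at C2 or β-elimination of the silyloxy group in aldehyde 7. The fallback sets out from 7 and builds the diene one double bond at a time. A Wittig reaction with the neutral stabilised ylide (triphenylphosphoranylidene)acetaldehyde in toluene gives (2E)-3-[(2S,3R,5R)-3-(tert-butyldimethylsilyloxy)-5-methyloxolan-2-yl]prop-2-enal F3. A Masamune–Roush olefination of F3 with triethyl phosphonoacetate (LiCl, DBU, MeCN) then returns to the route at 9.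

**Further compounds**

F1 | step 12 | 5-chloro-N-methoxy-2,4-bis(methoxymethoxy)benzamide | CONC(=O)c1cc(Cl)c(OCOC)cc1OCOC
F2 | step 9 | 4-nitrophenyl (2E,4E)-5-[(2S,3R,5R)-3-(tert-butyldimethylsilyloxy)-5-methyloxolan-2-yl]penta-2,4-dienoate | C[C@@H]1C[C@@H](O[Si](C)(C)C(C)(C)C)[C@H](/C=C/C=C/C(=O)Oc2ccc(cc2)[N+](=O)[O-])O1
F3 | step 7 | (2E)-3-[(2S,3R,5R)-3-(tert-butyldimethylsilyloxy)-5-methyloxolan-2-yl]prop-2-enal | C[C@@H]1C[C@@H](O[Si](C)(C)C(C)(C)C)[C@H](/C=C/C=O)O1
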